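A small charge of starting material turns more of itself into target: after 4.00 min at 75 °C the gamma run held 2.9% of its charge, and the theta run, with twice that charge, held 1.8%.

| setting | gamma | alpha | theta | beta | violet | teal | ochre | green |
|---|---|---|---|---|---|---|---|---|
| starting material | 34 mM | 17 mM | 68 mM | 34 mM | 34 mM (fed, over 5.0 min) | 34 mM | 34 mM | 34 mM (fed, over 5.0 min) |
| coupling partner | 35.7 mM | 35.7 mM | 35.7 mM | 18 mM | 35.7 mM | 35.7 mM (fed, over 30 s) | 35.7 mM (fed, over 5.0 min) | 35.7 mM |
| temperature | 75 °C | 90 °C | 75 °C | 90 °C |  | 90 °C | 90 °C | 90 °C |
| remark | run made earlier | run made earlier | run made earlier | run made earlier | the addition at 50 °C, then warmed to 90 °C; the feed brings no volume worth counting | all else is in the flask from the start; the feed brings no volume worth counting | all else is in the flask from the start; the feed brings no volume worth counting | all else is in the flask from the start; the feed brings no volume worth counting |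
| time |  |  |  |  | 6.0 min | 6.0 min | 6.0 min | 6.0 min |

| run | time / min | target / % |
|---|---|---|
| gamma | 2.00 | 1.3 |
| gamma | 4.00 | 2.9 |
| gamma | 5.00 | 3.8 |
| gamma | 8.00 | 6.7 |
| alpha | 0.667 | 0.3 |
| alpha | 1.50 | 2.4 |
| alpha | 3.00 | 6.8 |
| alpha | 5.00 | 11.5 |
| theta | 0.833 | 0 |
| theta | 2.00 | 1.1 |
| theta | 4.00 | 1.8 |
| theta | 10.0 | 2.8 |
| beta | 0.417 | 0 |
| beta | 0.833 | 0 |
| beta | 2.00 | 1.7 |
| beta | 5.00 | 3.1 |

(readings scatter by 0.5 percentage points)

- a species is counted by the starting material in it: one side product B counts as two
- the analysis behind the earlier runs scatters by 0.5 percentage points, standard deviation
- what may be going on: starting material + coupling partner -> intermediate; starting material -> side product A; coupling partner + intermediate -> target; coupling partner -> decomposition product; starting material + intermediate -> side product B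

- the best flask by amount of target, in percent of the starting material charged; "all alike" if 1.5 percentage points covers them all (violet / teal / ochre / green / all alike)
- amount of target at the end, in percent of the starting material charged, violet
- amount of target at the end, in percent of the starting material charged, teal
- amount of target at the end, in percent of the starting material charged, ochre
- amount of target at the end, in percent of the starting material charged, green

So doubling the charge multiplied the amount of target by just 1.24. That is an order in starting material of 0.312, a rough reading at such small values. We correct the alpha run to the beta run's charge of starting material with it, compare the two at 5.00 min, and get 1.22. We call this the partner order, the power of the coupling partner charge to which the amount of target answers at a fixed charge of starting material. It is the larger order.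

Two extreme flasks can be done in the head. In the first, everything is in at the start. We extend the alpha run along its last slope to 6.0 min and scale it by the order in starting material, which gives 8.60%. In the second, a reagent trickles in across the run and stands on average at half the level of the first, so the target shrinks by half raised to that reagent's order.

Teal, fed over 30 s, sits by the first extreme. Ochre and green, fed for 83.3% of the run, sit by the second. We therefore reckon 8.60% for teal, 3.70% for ochre and 6.93% for green. Violet is hot for 1.00 min. Counting its cold stage as nothing, we read the alpha run at that same hot time, between its readings at 0.667 min and 1.50 min, scale alike and get 0.707%.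

The forecast names teal, with 2% for violet, 9% for teal, 4% for ochre and 5.5% for green. For ochre it says “rate goes roughly as C²”, a steeper order than ours, yet its ochre figure stands close to ours. Its violet figure stands higher than ours.

    starting material + coupling partner → intermediate (k = 0.200 /M/s, Ea = 61.0 kJ/mol)
    starting material → side product A (k = 0.00310 /s, Ea = 113 kJ/mol)
    coupling partner + intermediate → target (k = 0.0430 /M/s, Ea = 51.0 kJ/mol)
    coupling partner → decomposition product (k = 1.10 × 10⁻⁵ /s, Ea = 126 kJ/mol)
    starting material + intermediate → side product B (k = 0.0890 /M/s, Ea = 68.0 kJ/mol)
    (constants at 90 °C)

The simulation names teal: violet 1.53%, teal 8.75%, ochre 4.14%, green 6.40%, each within the tolerance of the forecast. In ochre the coupling partner averaged 35.8% of its charge over the first 5.0 min. Applied to the teal result, the partner order gives ochre 3.76%, against the 4.14% found. Applied to violet with 61 mM of coupling partner, it gives 2.94%. That neighbouring flask gave 4.10%.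

(All runs are calculated with made-up constants; noise was put on by code.)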